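A ring cannot close on G.Q that does not yet exist, and G.Q cannot exist before Z has dissolved to G and G has met Q. The two flasks differ in temperature, and that invites a quarrel at the board.

- south-east: Z 0.10 M; Q 1.10 equiv; L 2.00 mM; temperature 70 °C; time 6.0 min
- north-west: Z 0.10 M; Q 1.10 equiv; L 2.00 mM; temperature 55 °C; time 6.0 min

- the best flask by amount of J, in percent of the Z charged; "all alike" if 1.5 percentage points covers them all (south-east / north-west / all alike)
- amount of J at the end, in percent of the Z charged, south-east
- amount of J at the end, in percent of the Z charged, north-west

    G + Q → G.Q (k1 = 0.046 M⁻¹ s⁻¹, Ea1 = 65.0 kJ mol⁻¹)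
    G.Q → J (k2 = 0.0059 s⁻¹, Ea2 = 95.0 kJ mol⁻¹)
    G + G.Q → G.G.Q (k3 = 0.0079 M⁻¹ s⁻¹, Ea3 = 53.0 kJ mol⁻¹)
    G + L → G.L (k4 = 1.7 M⁻¹ s⁻¹, Ea4 = 42.0 kJ mol⁻¹)
    Z ⇌ G, rate k5*(cs5 - [G]) while solid is left; crystals form when [G] > cs5 (cs5 = 0.098 M, k5 = 0.0058 s⁻¹)
    (constants at 70 °C)

- percent here means Z units held: one G.G.Q counts as two
- Z is a solid; its amount is given per volume of the solution
- at 70 °C the constants are as listed, elsewhere as the activation energies make them
- at the start none of Z is in solution
- what has only dissolved of Z counts as not reacted

The first chemist holds the feed view. Dissolution has a time of 2.87 min, the run of 6.0 min holds 2.09 of those times, and its coefficient 0.0058 s⁻¹ is listed with no activation energy, so it stands equal in both flasks. The first therefore expects the flasks to fall within 1.5 percentage points of each other.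

I hold the clock view, in which ring closure and activation by Q both lose speed on cooling, and I work in logarithms, where factors add. Going from 70 °C to 55 °C costs ring closure 0.661 in powers of ten, a factor of 4.6. At fixed temperatures that cost scales with the barrier, so activation by Q, with 65.0 kJ mol⁻¹ against 95.0 kJ mol⁻¹, costs 0.452.

From 0.0059 s⁻¹ I get 1.96 min in south-east and 8.97 min in north-west. Call this the closure clock, the half-life of G.Q by ring closure at the temperature of the flask. The run holds 3.06 clock lengths in south-east, which is longer than the clock. In north-west it holds 0.669, which is shorter.

So I name south-east as the better flask. Closure by itself gives a ratio of J of 4.6, and closure with activation, their logarithms added to 1.11, gives 13.1. My hand reckoning stops at that window and reaches no percentages.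

The forecast names south-east, with 29% (25% to 33%) there and 4.5% (3.5% to 5.5%) in north-west, the yield being “limited by the slow, high-barrier ring closure”.

The simulation gives south-east as the best flask, with 29.1% of J there and 4.53% in north-west. The ratio of 6.42 lies inside my window , and the gap of 25 points is wider than 1.5 points, so the clock view wins.

In north-west, 3.64 min passed before half of the turnover to G.Q was done, so the median G.Q has an age of 2.36 min at the end, shorter than the clock of 8.97 min. That age closes 16.7% of it, and north-west reads 16.9% of J in J plus G.Q. The feed view has its ground in the neighbour with 0.40 M of Z, at the same temperature and so on the same clock, where 67.2% of Z is still solid at the end, J stands at 3.51%, and J in J plus G.Q reads 17.5%.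

(The constants stand for no real mixture; the rest is arithmetic.)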